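Ring B is treated as a latent cyclohex-2-enone: C8 as carbonyl, flanked by C7 and C9, facing ring A through C6 and the quaternary C10. Cutting C6–C7 and C9–C10 gives β-cyclocitral (C6 aldehyde carbon, C10 its β-carbon) and a chiral 2-ethoxyallylboronate that carries C7–C9 and the whole side chain. One pot joins them: allylboration at C6, an anionic oxy-Cope shift that moves the allyl unit to C10 with transfer of chirality from the C6 carbinol to the quaternary centre, then hydrolysis and aldol condensation that close ring B. The enone is turned into the C7=C8 methyl alkene; the side-chain triol comes from a tartrate-controlled epoxidation.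

Key step: step 5

Remark: labdane numbering is used (ring A: C1–C5, C10; ring B: C5–C10; side chain C11–C16; C17 on C8, C18/C19 on C4, C20 on C10); the target is (5R,9R,10R,13S,14R), an ent-labdane.
Remark: geraniol, β-cyclocitral, 1-ethoxyvinylboronic acid pinacol ester and (−)-sparteine are taken as purchased.

Step 1
Reactants: 1 geraniol
Product: 2 geranyl tert-butyldiphenylsilyl ether
Conditions: t-BuPh2SiCl, imidazole, DMF, 0 °C to rt
Reagents that add atoms: tert-butyl(chloro)diphenylsilane, CC(C)(C)[Si](Cl)(c1ccccc1)c1ccccc1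
Why: Silyl ether formation at the primary allylic alcohol should give a group that survives organolithium, alkoxide, hydride and dilute acid and is removed by fluoride at the end.

Step 2
Reactants: 2 geranyl tert-butyldiphenylsilyl ether
Product: 3 (4E)-6-(tert-butyldiphenylsilyloxy)-4-methylhex-4-en-1-ol
Conditions: O3 (1.0 equiv), CH2Cl2/MeOH, −78 °C; then NaBH4, −78 to 0 °C
Reagents that add atoms: ozone, [O-][O+]=O
Why: Ozonolysis with reductive work-up should cleave the electron-rich distal trisubstituted alkene of the geranyl chain in preference to the alkene next to the bulky, inductively deactivating silyloxy group, and the hydride reduces the aldehyde to the primary alcohol (the future C9).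

Step 3
Reactants: 3 (4E)-6-(tert-butyldiphenylsilyloxy)-4-methylhex-4-en-1-ol
Product: 4 (4E)-6-(tert-butyldiphenylsilyloxy)-4-methylhex-4-en-1-yl N,N-diisopropylcarbamate
Conditions: i-Pr2NC(O)Cl, Et3N, CH2Cl2, reflux
Reagents that add atoms: N,N-diisopropylcarbamoyl chloride, CC(C)N(C(C)C)C(Cl)=O
Why: O-Carbamoylation installs the directing and leaving group needed for asymmetric α-lithiation.

Step 4
Reactants: 4 (4E)-6-(tert-butyldiphenylsilyloxy)-4-methylhex-4-en-1-yl N,N-diisopropylcarbamate; 5 2-(1-ethoxyvinyl)-4,4,5,5-tetramethyl-1,3,2-dioxaborolane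
Product: 8 2-[(3R,6E)-8-(tert-butyldiphenylsilyloxy)-2-ethoxy-6-methylocta-1,6-dien-3-yl]-4,4,5,5-tetramethyl-1,3,2-dioxaborolane, via lithiated carbamate 6 (not isolated), via boronate complex 7 (not isolated)
Conditions: s-BuLi, (−)-sparteine, Et2O, −78 °C; then 5, −78 °C; then MgBr2·OEt2, −78 to 35 °C
Reagents that add atoms: none
Why: Sparteine-mediated enantioselective deprotonation (removal of the pro-S hydrogen) gives the (S)-organolithium 6, which is borylated with retention to 7, and the 1,2-metalate rearrangement (lithiation–borylation) moves the ethoxyvinyl group from boron to carbon with inversion, which should set the (R) boron-bearing centre (the future C9) of 8.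

Step 5
Reactants: 8 2-[(3R,6E)-8-(tert-butyldiphenylsilyloxy)-2-ethoxy-6-methylocta-1,6-dien-3-yl]-4,4,5,5-tetramethyl-1,3,2-dioxaborolane; 9 β-cyclocitral
Product: 14 15-(tert-butyldiphenylsilyloxy)-17-nor-9-epi-ent-labda-6,13E-dien-8-one, via borate ester 10 (not isolated), via potassium alkoxide 11 (not isolated), via potassium enolate 12 (not isolated), via keto aldehyde 13 (not isolated)
Conditions: toluene, 60 °C; then KOt-Bu, 18-crown-6, THF, 0 to 45 °C; then 2 M HCl, THF, 0 to 40 °C
Reagents that add atoms: water, O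
Why: Allylboration: the γ-carbon C7 of 8 adds to the C6 aldehyde of 9 through a closed six-membered chair transition state with the cyclohexenyl group equatorial and the side chain on the boron-bearing carbon pseudo-axial (as expected for a 2-substituted pinacol allylboronate), which should relay the C9–B configuration to (6R) in 10 and place C11 cis to C7. tert-Butoxide then frees the potassium alkoxide 11, whose anionic oxy-Cope [3,3] shift runs through a chair with C6–O equatorial (the C20 methyl on the ring alkene is forced axial), forms C9–C10 and so sets the quaternary C10 from C6, while the first C6–C7 link is given up. Acid hydrolyses the 2-ethoxyalkene of 12 to the methyl ketone 13, and the C7 enol closes ring B onto the C6 aldehyde by a 6-(enolendo)-exo-trig aldol addition followed by dehydration, which is where the final C6–C7 bond is made. The closest known reaction type is the Robinson-type Michael–aldol (3+3) annulation of a ketone with an enal, the hindered Michael step being replaced here by 1,2-addition and [3,3] shift. C5 is expected to settle trans (the α-formyl centre equilibrates and both ring B bonds sit equatorial on ring A), whereas C9 should emerge mainly with the side chain axial (trans to C20) and is corrected in step 6. The step needs γ-selective, face-selective allylboration and a chair oxy-Cope shift; the closed boron transition state, the axial C20 methyl, and the fact that every other aldol pairing would give a four-membered ring should secure this.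

Step 6
Reactants: 14 15-(tert-butyldiphenylsilyloxy)-17-nor-9-epi-ent-labda-6,13E-dien-8-one
Product: 16 15-(tert-butyldiphenylsilyloxy)-17-nor-ent-labda-6,13E-dien-8-one, via lithium dienolate 15 (not isolated)
Conditions: LiN(i-Pr)2, THF, −78 to −40 °C; then AcOH, −78 °C
Reagents that add atoms: none
Why: Kinetic α′-deprotonation at C9 gives the cross-conjugated dienolate 15, and kinetic protonation should occur on the face opposite the axial C20 methyl, so that H9 ends trans and C11 cis to C20 and both C9 epimers converge on 16.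

Step 7
Reactants: 16 15-(tert-butyldiphenylsilyloxy)-17-nor-ent-labda-6,13E-dien-8-one
Product: 18 15-(tert-butyldiphenylsilyloxy)-17-nor-ent-labda-7,13E-dien-8-yl trifluoromethanesulfonate, via lithium enolate 17 (not isolated)
Conditions: LiBH(s-Bu)3, THF, −78 °C; then PhNTf2, −78 to 0 °C
Reagents that add atoms: N-phenyl-bis(trifluoromethanesulfonimide), O=S(=O)(N(c1ccccc1)S(=O)(=O)C(F)(F)F)C(F)(F)F
Why: Conjugate (1,4) hydride reduction of the enone gives the C7=C8 enolate regiospecifically, and O-triflation fixes the alkene between C7 and C8 without touching C9.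

Step 8
Reactants: 18 15-(tert-butyldiphenylsilyloxy)-17-nor-ent-labda-7,13E-dien-8-yl trifluoromethanesulfonate
Product: 19 ent-labda-7,13E-dien-15-yl tert-butyldiphenylsilyl ether
Conditions: MeMgBr, Fe(acac)3 (5 mol %), THF/NMP, −30 to 0 °C
Reagents that add atoms: methylmagnesium bromide, C[Mg]Br
Why: Iron-catalysed cross-coupling of the alkenyl triflate with the methyl Grignard reagent should put the C17 methyl on C8 and keep the alkene at C7=C8.

Step 9
Reactants: 19 ent-labda-7,13E-dien-15-yl tert-butyldiphenylsilyl ether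
Product: 20 ent-labda-7,13E-dien-15-ol
Conditions: Bu4NF, THF, 0 °C to rt
Reagents that add atoms: none
Why: Fluoride-induced desilylation frees the allylic alcohol that directs the next step.

Step 10
Reactants: 20 ent-labda-7,13E-dien-15-ol
Product: 21 (13S,14S)-13,14-epoxy-ent-labd-7-en-15-ol
Conditions: Ti(Oi-Pr)4, L-(+)-diethyl tartrate, t-BuOOH, 4 Å molecular sieves, CH2Cl2, −20 °C
Reagents that add atoms: tert-butyl hydroperoxide, CC(C)(C)OO
Why: The Katsuki–Sharpless asymmetric epoxidation is directed by the allylic hydroxyl, so only the C13=C14 alkene should react while C7=C8 is left, and the L-(+)-tartrate ligand should give the (13S,14S) epoxide under reagent control, as it does for geraniol.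

Step 11
Reactants: 21 (13S,14S)-13,14-epoxy-ent-labd-7-en-15-ol
Product: 23 (13S,14R)-ent-labd-7-ene-13,14,15-triol, via terminal epoxide 22 (not isolated)
Conditions: NaOH (0.5 M), t-BuOH/H2O, 75 °C
Reagents that add atoms: water, O
Why: In the Payne rearrangement the C15 alkoxide opens the epoxide at C14 with inversion to the terminal epoxide 22, which hydroxide opens at the unhindered C15, so that C14 becomes R and C13 stays S.

Step 12
Reactants: 23 (13S,14R)-ent-labd-7-ene-13,14,15-triol
Product: 24 (13S,14R)-14,15-diacetoxy-ent-labd-7-en-13-ol (CNP0545929.1)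
Conditions: Ac2O, pyridine, DMAP (cat.), CH2Cl2, 0 °C
Reagents that add atoms: acetic anhydride, CC(=O)OC(C)=O
Why: Acetylation should esterify the primary and secondary hydroxyls, while the tertiary C13 hydroxyl is too hindered to react under these conditions.

Compound list
1 | geraniol | CC(C)=CCC/C(C)=C/CO | starting material
2 | geranyl tert-butyldiphenylsilyl ether | CC(C)=CCC/C(C)=C/CO[Si](c1ccccc1)(c1ccccc1)C(C)(C)C | intermediate
3 | (4E)-6-(tert-butyldiphenylsilyloxy)-4-methylhex-4-en-1-ol | OCCC/C(C)=C/CO[Si](c1ccccc1)(c1ccccc1)C(C)(C)C | intermediate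
4 | (4E)-6-(tert-butyldiphenylsilyloxy)-4-methylhex-4-en-1-yl N,N-diisopropylcarbamate | CC(C)N(C(C)C)C(=O)OCCC/C(C)=C/CO[Si](c1ccccc1)(c1ccccc1)C(C)(C)C | intermediate
5 | 2-(1-ethoxyvinyl)-4,4,5,5-tetramethyl-1,3,2-dioxaborolane | CCOC(=C)B1OC(C)(C)C(C)(C)O1 | starting material
6 | (S)-α-lithiated carbamate (sparteine complex, ligand not drawn) | [Li][C@H](OC(=O)N(C(C)C)C(C)C)CC/C(C)=C/CO[Si](c1ccccc1)(c1ccccc1)C(C)(C)C | intermediate (not isolated)
7 | lithium boronate complex of 6 and 5 | [Li+].CCOC(=C)[B-]1(OC(C)(C)C(C)(C)O1)[C@H](OC(=O)N(C(C)C)C(C)C)CC/C(C)=C/CO[Si](c2ccccc2)(c2ccccc2)C(C)(C)C | intermediate (not isolated)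
8 | 2-[(3R,6E)-8-(tert-butyldiphenylsilyloxy)-2-ethoxy-6-methylocta-1,6-dien-3-yl]-4,4,5,5-tetramethyl-1,3,2-dioxaborolane | CCOC(=C)[C@H](B1OC(C)(C)C(C)(C)O1)CC/C(C)=C/CO[Si](c2ccccc2)(c2ccccc2)C(C)(C)C | intermediate
9 | β-cyclocitral (2,6,6-trimethylcyclohex-1-ene-1-carbaldehyde) | CC1=C(C=O)C(C)(C)CCC1 | starting material
10 | pinacol borate of the (6R)-homoallylic alcohol, enol ether with C11 cis to C7 | CC1=C(C(C)(C)CCC1)[C@H](OB2OC(C)(C)C(C)(C)O2)C/C(OCC)=C\CC/C(C)=C/CO[Si](c3ccccc3)(c3ccccc3)C(C)(C)C | intermediate (not isolated)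
11 | potassium (6R)-alkoxide of the same 1,5-diene | [K+].CC1=C(C(C)(C)CCC1)[C@H]([O-])C/C(OCC)=C\CC/C(C)=C/CO[Si](c2ccccc2)(c2ccccc2)C(C)(C)C | intermediate (not isolated)
12 | potassium enolate of the C6 aldehyde after the [3,3] shift (C10 quaternary, C9 with side chain trans to C20, 2-ethoxyallyl group intact) | [K+].CCOC(=C)[C@H](CC/C(C)=C/CO[Si](c1ccccc1)(c1ccccc1)C(C)(C)C)[C@]2(C)CCCC(C)(C)/C2=C\[O-] | intermediate (not isolated)
13 | keto aldehyde (C8 methyl ketone, C6 aldehyde trans to C9 on ring A) | CC(C)(C)[Si](c1ccccc1)(c1ccccc1)OC/C=C(\C)CC[C@@H](C(C)=O)[C@]2(C)CCCC(C)(C)[C@H]2C=O | intermediate (not isolated)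
14 | 15-(tert-butyldiphenylsilyloxy)-17-nor-9-epi-ent-labda-6,13E-dien-8-one | CC(C)(C)[Si](c1ccccc1)(c1ccccc1)OC/C=C(\C)CC[C@H]2C(=O)C=C[C@@H]3C(C)(C)CCC[C@@]23C | intermediate
15 | lithium cross-conjugated dienolate (C8–O, C8=C9, C6=C7) | [Li+].[O-]C1=C(CC/C(C)=C/CO[Si](c3ccccc3)(c3ccccc3)C(C)(C)C)[C@]2(C)CCCC(C)(C)[C@H]2C=C1 | intermediate (not isolated)
16 | 15-(tert-butyldiphenylsilyloxy)-17-nor-ent-labda-6,13E-dien-8-one | CC(C)(C)[Si](c1ccccc1)(c1ccccc1)OC/C=C(\C)CC[C@@H]2C(=O)C=C[C@@H]3C(C)(C)CCC[C@@]23C | intermediate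
17 | lithium C7=C8 enolate | [Li+].CC(C)(C)[Si](c1ccccc1)(c1ccccc1)OC/C=C(\C)CC[C@@H]2C([O-])=CC[C@@H]3C(C)(C)CCC[C@@]23C | intermediate (not isolated)
18 | 15-(tert-butyldiphenylsilyloxy)-17-nor-ent-labda-7,13E-dien-8-yl trifluoromethanesulfonate | CC(C)(C)[Si](c1ccccc1)(c1ccccc1)OC/C=C(\C)CC[C@@H]2C(OS(=O)(=O)C(F)(F)F)=CC[C@@H]3C(C)(C)CCC[C@@]23C | intermediate
19 | ent-labda-7,13E-dien-15-yl tert-butyldiphenylsilyl ether | CC(C)(C)[Si](c1ccccc1)(c1ccccc1)OC/C=C(\C)CC[C@@H]2C(C)=CC[C@@H]3C(C)(C)CCC[C@@]23C | intermediate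
20 | ent-labda-7,13E-dien-15-ol | OC/C=C(\C)CC[C@@H]1C(C)=CC[C@@H]2C(C)(C)CCC[C@@]12C | intermediate
21 | (13S,14S)-13,14-epoxy-ent-labd-7-en-15-ol | OC[C@@H]1O[C@@]1(C)CC[C@@H]2C(C)=CC[C@@H]3C(C)(C)CCC[C@@]23C | intermediate
22 | (13S,14R)-14,15-epoxy-ent-labd-7-en-13-ol | C1O[C@H]1[C@@](C)(O)CC[C@@H]2C(C)=CC[C@@H]3C(C)(C)CCC[C@@]23C | intermediate (not isolated)
23 | (13S,14R)-ent-labd-7-ene-13,14,15-triol | OC[C@@H](O)[C@@](C)(O)CC[C@@H]1C(C)=CC[C@@H]2C(C)(C)CCC[C@@]12C | intermediate
24 | (13S,14R)-14,15-diacetoxy-ent-labd-7-en-13-ol (CNP0545929.1) | CC(=O)OC[C@@H](OC(C)=O)[C@@](C)(O)CC[C@@H]1C(C)=CC[C@@H]2C(C)(C)CCC[C@@]12C | target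

Total step count: 12. Longest linear sequence: 12 steps (1 to 24).

Steps most likely to fail

Step 5. The allylboration of the hindered aldehyde may be slow or may not hold one orientation of the side chain on the boron-bearing carbon, which would erode the transfer of chirality. The alkoxide may not be released cleanly from boron before the [3,3] shift, and the silyl ether may suffer in the acid phase. The fallback separates the events and removes boron before the rearrangement. It sets out from 8 and 9: allylboration followed by a non-acidic work-up (triethanolamine) should give the free (6R)-homoallylic alcohol F1. Its potassium alkoxide (KH, 18-crown-6, THF) should undergo the anionic oxy-Cope shift, and a buffered quench should give the aldehyde that still carries the 2-ethoxyallyl group F2. Dilute HCl in THF then hydrolyses the enol ether and closes ring B, and the route is rejoined at 14.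

Step 4. The 1,2-migration of the electron-rich 1-ethoxyvinyl group may be sluggish, or the enol ether may not survive MgBr2·OEt2. The fallback carries the ketone in masked form as a plain vinyl group. It sets out from 4: the same lithiation, then 4,4,5,5-tetramethyl-2-vinyl-1,3,2-dioxaborolane, should give the (R)-α-substituted allylboronate F3 by a well-precedented vinyl migration. Allylboration of 9 with F3, then KH and 18-crown-6, should give the aldehyde that bears a vinyl group on C9 F4. Wacker oxidation (PdCl2, CuCl, O2, DMF/H2O) converts the terminal vinyl group into the methyl ketone, which is keto aldehyde 13, and dilute HCl closes it; the route is rejoined at 14.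

Step 6. Deprotonation may compete at C5 (γ) instead of C9, or the protonation of the dienolate may not be face-selective. The fallback uses thermodynamic instead of kinetic control. It sets out from 14: conjugate reduction with LiBH(s-Bu)3 and a methanol quench should give the saturated 9-epi ketone F5, and NaOMe in MeOH should equilibrate C9 towards the ketone with the equatorial side chain F6. Kinetic deprotonation at the C7 methylene with KN(SiMe3)2 at −78 °C and trapping with PhNTf2 then gives the enol triflate, and the route is rejoined at 18.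

Further compounds
F1 | step 5 | (6R)-homoallylic alcohol, free form of 10 | CC1=C(C(C)(C)CCC1)[C@H](O)C/C(OCC)=C\CC/C(C)=C/CO[Si](c2ccccc2)(c2ccccc2)C(C)(C)C
F2 | step 5 | C6 aldehyde with the 2-ethoxyallyl group on C9, protonated form of 12 | CCOC(=C)[C@H](CC/C(C)=C/CO[Si](c1ccccc1)(c1ccccc1)C(C)(C)C)[C@]2(C)CCCC(C)(C)[C@H]2C=O
F3 | step 4 | 2-[(3R,6E)-8-(tert-butyldiphenylsilyloxy)-6-methylocta-1,6-dien-3-yl]-4,4,5,5-tetramethyl-1,3,2-dioxaborolane | C=C[C@H](B1OC(C)(C)C(C)(C)O1)CC/C(C)=C/CO[Si](c2ccccc2)(c2ccccc2)C(C)(C)C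
F4 | step 4 | C6 aldehyde with a vinyl group on C9 | C=C[C@H](CC/C(C)=C/CO[Si](c1ccccc1)(c1ccccc1)C(C)(C)C)[C@]2(C)CCCC(C)(C)[C@H]2C=O
F5 | step 6 | 15-(tert-butyldiphenylsilyloxy)-17-nor-9-epi-ent-labd-13E-en-8-one | CC(C)(C)[Si](c1ccccc1)(c1ccccc1)OC/C=C(\C)CC[C@H]2C(=O)CC[C@@H]3C(C)(C)CCC[C@@]23C
F6 | step 6 | 15-(tert-butyldiphenylsilyloxy)-17-nor-ent-labd-13E-en-8-one | CC(C)(C)[Si](c1ccccc1)(c1ccccc1)OC/C=C(\C)CC[C@@H]2C(=O)CC[C@@H]3C(C)(C)CCC[C@@]23C
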